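The route rests on one disconnection, the C8–C9 bond of the cyclopentane (ring C5–C6–C7–C8–C9, iridoid numbering). C8 carries the tertiary hydroxyl β to C1, and O7–C7–C8–C10–O10 is the backbone of a 4-alkyl-2,2-dimethyl-1,3-dioxan-5-one, so C8–C9 is an aldol bond to a ketone held in a dioxane ring. In a single operation the proline enamine of the C1 aldehyde adds through C9 to that ketone: the cyclopentane closes cis-fused to the dioxane, and C8 and C9 are set. The precursor 11 is an open-chain keto aldehyde, the (S)-4-substituted dioxanone whose side chain carries at C5 a dimethyl malonate group (C3, C4, C11) and the CH2CHO arm (C9, C1).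

Key step: step 6

Remark: iridoid numbering is used for all intermediates (C1 acetal carbon, O2, C3=C4, C11 on C4, C5 and C9 ring-fusion carbons, C6, C7, C8, C10 on C8). Hydrazone C=N geometry is left unassigned. Lactol 15 is an equilibrating pair of C1 anomers and is drawn without configuration at C1.

Step 1
Reactants: 1 2,2-dimethyl-1,3-dioxan-5-one; 2 SAMP, (S)-1-amino-2-(methoxymethyl)pyrrolidine
Product: 3 (S)-N-(2,2-dimethyl-1,3-dioxan-5-ylidene)-2-(methoxymethyl)pyrrolidin-1-amine
Conditions: cyclohexane, reflux, Dean–Stark
Reagents that add atoms: none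
Why: Hydrazone formation (condensation) of the unhindered ketone with the N-amino auxiliary is driven by removal of water and creates no stereocentre.

Step 2
Reactants: 3 SAMP hydrazone; 4 allyl bromide
Product: 6 (S)-N-[(4S)-4-allyl-2,2-dimethyl-1,3-dioxan-5-ylidene]-2-(methoxymethyl)pyrrolidin-1-amine, via lithium azaenolate 5 (not isolated)
Conditions: t-BuLi, THF, −78 °C; allyl bromide, −100 °C → rt
Reagents that add atoms: none
Why: SAMP-hydrazone α-alkylation: the lithium azaenolate, rigidified by Li–OMe chelation, should be allylated on the face away from the pyrrolidine substituent, which sets C7 as (S).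

Step 3
Reactants: 6 allylated hydrazone
Product: 7 (4S)-4-allyl-2,2-dimethyl-1,3-dioxan-5-one
Conditions: sat. aq. oxalic acid, Et2O, rt
Reagents that add atoms: water, O
Why: Two-phase oxalic acid hydrolysis of the hydrazone should release the α-alkoxy ketone without epimerising C7 and without touching the acetonide.

Step 4
Reactants: 7 allyl ketone; 8 (E)-but-2-enal (crotonaldehyde)
Product: 9 (2E)-4-[(4S)-2,2-dimethyl-5-oxo-1,3-dioxan-4-yl]but-2-enal
Conditions: crotonaldehyde (5 equiv), second-generation Hoveyda–Grubbs catalyst RuCl2(H2IMes)(=CH-C6H4-2-OiPr) (3 mol %), CH2Cl2, 40 °C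
Reagents that add atoms: none
Why: Olefin cross-metathesis of a terminal alkene with an electron-poor partner should give the E-enal selectively under neutral conditions that leave the ketone, the acetonide and C7 alone.

Step 5
Reactants: 9 enal; 10 dimethyl malonate
Product: 11 dimethyl 2-[(2S)-1-[(4S)-2,2-dimethyl-5-oxo-1,3-dioxan-4-yl]-4-oxobutan-2-yl]propanedioate
Conditions: dimethyl malonate (1.5 equiv), (R)-2-{bis[3,5-bis(trifluoromethyl)phenyl](trimethylsilyloxy)methyl}pyrrolidine (10 mol %), EtOH, 0 °C
Reagents that add atoms: none
Why: Iminium-catalysed Michael addition of a malonate to an aliphatic enal: the (R)-diarylprolinol silyl ether shields one face of the E-iminium ion, so the malonate should add to C5 from the other face and give (S)-C5 under catalyst control, while in ethanol the product enamine is protonated and hydrolysed before it can add to the ketone.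

Step 6
Reactants: 11 keto aldehyde
Product: 12 dimethyl 2-[(4aR,5S,6S,7aS)-5-formyl-4a-hydroxy-2,2-dimethylhexahydrocyclopenta[d][1,3]dioxin-6-yl]propanedioate
Conditions: L-proline (20 mol %), DMSO (0.05 M), rt
Reagents that add atoms: none
Why: L-Proline should condense with the C1 aldehyde to give the E-enamine, whose C9 adds to the C8 ketone; hydrolysis then releases the β-hydroxy aldehyde, the closest known reaction type being the proline-catalysed intramolecular enolexo aldol addition of dialdehydes and keto aldehydes. The cyclopentane C5–C6–C7–C8–C9 closes in the 5-enolexo-exo-trig mode. C8 is controlled by the substrate: the short tether from (S)-C7 can reach only the ketone face that gives a cis ring fusion, so the new hydroxyl ends trans to O7 while C10 stays cis to O7. C9 is controlled by the catalyst: in the hydrogen-bonded transition state the carboxylic acid binds the C8 carbonyl oxygen and places C1 syn to it, which puts the formyl group cis to the C8 hydroxyl and to the C5 branch, and L-proline is the enantiomer whose directed face coincides with the face allowed by the cis fusion. The step needs chemoselectivity for the aldehyde enamine and an aldol stop without dehydration or retro-Michael loss of malonate. The ketone could react only through a tetrasubstituted enamine or a seven-membered closure, its two α-oxygens make it a strong acceptor for the fast five-membered closure, and neutral proline at room temperature should not dehydrate a tertiary aldol.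

Step 7
Reactants: 12 aldol
Product: 13 2-[4a-hydroxy-5-(hydroxymethyl)-2,2-dimethylhexahydrocyclopenta[d][1,3]dioxin-6-yl]propane-1,3-diol (ring configuration as in 12)
Conditions: LiAlH4 (4 equiv), THF, −78 → 0 °C; aq. potassium sodium tartrate
Reagents that add atoms: none
Why: Hydride reduction: LiAlH4 should reduce the aldehyde at −78 °C before any retro-aldol can occur and then both malonate esters, leaving the acetonide and the tertiary alcohol and changing no stereocentre.

Step 8
Reactants: 13 tetraol
Product: 15 tricyclic lactol aldehyde (iridoid 1-hydroxy-4-formyl-8-hydroxy-7,10-O-isopropylidene compound), via trialdehyde 14 (not isolated)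
Conditions: (COCl)2 (3.6 equiv), DMSO, CH2Cl2, −78 °C; Et3N, −78 → 0 °C
Reagents that add atoms: none
Why: Swern oxidation activates all three primary alcohols before base is added, so the three aldehydes should appear together and no lactol meets active oxidant; the 2-substituted malondialdehyde then enolises and its enol oxygen adds to the C1 aldehyde (hemiacetal formation), closing the pyran ring cis-fused at C5/C9.

Step 9
Reactants: 15 lactol aldehyde; 16 (3S)-3-methylpentanoic acid
Product: 17 (1S)-1-O-[(3S)-3-methylpentanoyl] ester of 15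
Conditions: DCC, DMAP (0.1 equiv), CH2Cl2, 0 °C
Reagents that add atoms: none
Why: Steglich esterification should acylate only the lactol hydroxyl (the tertiary C8 alcohol is inert), and as the anomers equilibrate the ester is expected on the convex face, trans to the C9–C8 bond in the anomerically favoured axial position, which is (S)-C1.

Step 10
Reactants: 17 acetonide ester
Product: 18 (1S)-1-O-[(3S)-3-methylpentanoyl]-4-formyl iridoid 7,8,10-triol
Conditions: AcOH/H2O (4:1), 40 °C
Reagents that add atoms: none
Why: Acid hydrolysis of the strained 1,3-dioxane acetonide should spare the anomeric ester and the enol ether, because the ring oxygen belongs to a vinylogous formate (O2–C3=C4–CHO) that disfavours oxocarbenium formation at C1.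

Step 11
Reactants: 19 (E)-4-hydroxycinnamic acid (p-coumaric acid)
Product: 21 (E)-4-(tert-butyldimethylsilyloxy)cinnamic acid, via bis-silyl derivative 20 (not isolated)
Conditions: TBSCl (2.2 equiv), imidazole, DMF, rt; then AcOH/H2O/THF, rt
Reagents that add atoms: tert-butyldimethylsilyl chloride (TBSCl), CC(C)(C)[Si](C)(C)Cl
Why: Silylation of phenol and acid followed by selective hydrolysis of the labile silyl ester should leave the aryl silyl ether and give the phenol-protected acid.

Step 12
Reactants: 18 triol; 21 silyl-protected coumaric acid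
Product: 22 10-O-[(E)-4-(tert-butyldimethylsilyloxy)cinnamoyl] ester of 18
Conditions: DCC, DMAP (0.1 equiv), CH2Cl2, −20 → 0 °C
Reagents that add atoms: none
Why: Steglich esterification under kinetic control with one equivalent of acid should acylate the primary C10 hydroxyl in preference to the secondary C7 and tertiary C8 hydroxyls.

Step 13
Reactants: 22 silyl ether
Product: 23 10-O-[(E)-4-hydroxycinnamoyl] ester of 18 (C11 aldehyde)
Conditions: TBAF, AcOH (1:1), THF, 0 °C
Reagents that add atoms: none
Why: Fluoride-mediated desilylation: an aryl silyl ether should be cleaved quickly by buffered TBAF under conditions that leave the alkyl esters, the anomeric ester and the aldehyde intact.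

Step 14
Reactants: 23 phenol aldehyde
Product: 24 CNP0241834.1, (1S,4aS,6S,7R,7aS)-6,7-dihydroxy-4-(hydroxymethyl)-7-{[(2E)-3-(4-hydroxyphenyl)prop-2-enoyl]oxymethyl}-1,4a,5,6,7,7a-hexahydrocyclopenta[c]pyran-1-yl (3S)-3-methylpentanoate
Conditions: NaBH4, CeCl3·7H2O, MeOH, −40 °C; pH 7 phosphate buffer
Reagents that add atoms: none
Why: Luche reduction should give selective 1,2-reduction of the C11 aldehyde (a vinylogous formate) to the allylic alcohol at low temperature without touching the cinnamate, the anomeric ester or the enol ether, and the neutral work-up protects the acid-sensitive product.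

Compound list
1 | 2,2-dimethyl-1,3-dioxan-5-one | CC1(C)OCC(=O)CO1 | starting material
2 | SAMP, (S)-1-amino-2-(methoxymethyl)pyrrolidine | COC[C@@H]1CCCN1N | starting material
3 | (S)-N-(2,2-dimethyl-1,3-dioxan-5-ylidene)-2-(methoxymethyl)pyrrolidin-1-amine | COC[C@@H]1CCCN1N=C1COC(C)(C)OC1 | intermediate
4 | allyl bromide | C=CCBr | starting material
5 | lithium azaenolate of 3 (not isolated) | COC[C@@H]1CCCN1N([Li])C1=COC(C)(C)OC1 | intermediate
6 | (S)-N-[(4S)-4-allyl-2,2-dimethyl-1,3-dioxan-5-ylidene]-2-(methoxymethyl)pyrrolidin-1-amine | COC[C@@H]1CCCN1N=C1COC(C)(C)O[C@H]1CC=C | intermediate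
7 | (4S)-4-allyl-2,2-dimethyl-1,3-dioxan-5-one | C=CC[C@@H]1OC(C)(C)OCC1=O | intermediate
8 | (E)-but-2-enal (crotonaldehyde) | C/C=C/C=O | starting material
9 | (2E)-4-[(4S)-2,2-dimethyl-5-oxo-1,3-dioxan-4-yl]but-2-enal | O=C/C=C/C[C@@H]1OC(C)(C)OCC1=O | intermediate
10 | dimethyl malonate | COC(=O)CC(=O)OC | starting material
11 | dimethyl 2-[(2S)-1-[(4S)-2,2-dimethyl-5-oxo-1,3-dioxan-4-yl]-4-oxobutan-2-yl]propanedioate (key-step precursor) | O=CC[C@@H](C(C(=O)OC)C(=O)OC)C[C@@H]1OC(C)(C)OCC1=O | intermediate
12 | dimethyl 2-[(4aR,5S,6S,7aS)-5-formyl-4a-hydroxy-2,2-dimethylhexahydrocyclopenta[d][1,3]dioxin-6-yl]propanedioate (key-step product; formyl, C8 hydroxyl and malonate branch on the face opposite to O7 and C10) | O=C[C@H]1[C@@H](C(C(=O)OC)C(=O)OC)C[C@@H]2OC(C)(C)OC[C@]12O | intermediate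
13 | 2-[4a-hydroxy-5-(hydroxymethyl)-2,2-dimethylhexahydrocyclopenta[d][1,3]dioxin-6-yl]propane-1,3-diol, ring configuration as in 12 | OC[C@H]1[C@@H](C(CO)CO)C[C@@H]2OC(C)(C)OC[C@]12O | intermediate
14 | 2-[5-formyl-4a-hydroxy-2,2-dimethylhexahydrocyclopenta[d][1,3]dioxin-6-yl]propanedial, ring configuration as in 12 (not isolated) | O=C[C@H]1[C@@H](C(C=O)C=O)C[C@@H]2OC(C)(C)OC[C@]12O | intermediate
15 | tricyclic lactol aldehyde: iridoid 1-hydroxy-4-formyl-8-hydroxy-7,10-O-isopropylidene compound, C5, C7, C8, C9 as in the target, C1 anomers | OC1OC=C(C=O)[C@H]2C[C@@H]3OC(C)(C)OC[C@]3(O)[C@@H]12 | intermediate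
16 | (3S)-3-methylpentanoic acid | CC[C@H](C)CC(=O)O | starting material
17 | (1S)-1-O-[(3S)-3-methylpentanoyl] ester of 15 | CC[C@H](C)CC(=O)O[C@@H]1OC=C(C=O)[C@H]2C[C@@H]3OC(C)(C)OC[C@]3(O)[C@@H]12 | intermediate
18 | (1S)-1-O-[(3S)-3-methylpentanoyl]-4-formyl iridoid 7,8,10-triol | CC[C@H](C)CC(=O)O[C@@H]1OC=C(C=O)[C@H]2C[C@H](O)[C@](O)(CO)[C@@H]12 | intermediate
19 | (E)-4-hydroxycinnamic acid (p-coumaric acid) | OC(=O)/C=C/c1ccc(O)cc1 | starting material
20 | tert-butyldimethylsilyl (E)-4-(tert-butyldimethylsilyloxy)cinnamate (not isolated) | CC(C)(C)[Si](C)(C)OC(=O)/C=C/c1ccc(O[Si](C)(C)C(C)(C)C)cc1 | intermediate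
21 | (E)-4-(tert-butyldimethylsilyloxy)cinnamic acid | OC(=O)/C=C/c1ccc(O[Si](C)(C)C(C)(C)C)cc1 | intermediate
22 | 10-O-[(E)-4-(tert-butyldimethylsilyloxy)cinnamoyl] ester of 18 | CC[C@H](C)CC(=O)O[C@@H]1OC=C(C=O)[C@H]2C[C@H](O)[C@](O)(COC(=O)/C=C/c3ccc(O[Si](C)(C)C(C)(C)C)cc3)[C@@H]12 | intermediate
23 | 10-O-[(E)-4-hydroxycinnamoyl] ester of 18 (C11 aldehyde) | CC[C@H](C)CC(=O)O[C@@H]1OC=C(C=O)[C@H]2C[C@H](O)[C@](O)(COC(=O)/C=C/c3ccc(O)cc3)[C@@H]12 | intermediate
24 | CNP0241834.1 | CC[C@H](C)CC(=O)O[C@@H]1OC=C(CO)[C@H]2C[C@H](O)[C@](O)(COC(=O)/C=C/c3ccc(O)cc3)[C@@H]12 | target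

Total step count: 14. Longest linear sequence: 13 steps (steps 1–10 and 12–14, from 2,2-dimethyl-1,3-dioxan-5-one); step 11 is a one-step side branch.

Steps most likely to fail

Step 6. What may go wrong is insufficient facial selectivity at C9 in the enamine addition, leaving the formyl group trans to the C5 branch, together with some erosion at C5 by retro-Michael loss of malonate if the closure is slow. The fallback sets out from 11 and comes back at 15. The aldol is taken on regardless of C9: the C9-epimeric aldol F1 is reduced with LiAlH4 to the C9-epimeric tetraol F2 and oxidised under the conditions of step 8 to the C9-epimeric trialdehyde F3. In F3, C9 is again α to an aldehyde; catalytic DBU in CH2Cl2 should equilibrate it through the enol, and the epimer 14 is withdrawn as the more stable cis-fused lactol, so the material converges on 15. Control at C9 thus passes from the catalyst to the thermodynamics of pyran closure, the known behaviour of iridoid di- and trialdehydes.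

Step 8. What may go wrong is retro-aldol cleavage or β-elimination across C8–C9 once C1 is again an aldehyde in the presence of amine base, made worse if the free tertiary hydroxyl is itself activated by the chlorosulfonium salt. The fallback sets out from 12 and comes back at 18. The tertiary alcohol is capped first (TMSOTf, 2,6-lutidine, CH2Cl2, −78 °C) to give the 8-O-trimethylsilyl aldol F4. LiAlH4 then gives the 8-O-trimethylsilyl triol F5, and Swern oxidation gives the 8-O-trimethylsilyl trialdehyde F6, which should close to the 8-O-trimethylsilyl lactol F7. Esterification with 16 as in step 9 gives the 8-O-trimethylsilyl ester F8, and the aqueous acetic acid of step 10 removes the silyl ether together with the acetonide to reach 18. With O8 capped, neither retro-aldol nor activation of the tertiary oxygen is possible during the oxidation.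

Step 12. What may go wrong is incomplete discrimination between the neopentyl-type primary C10 hydroxyl and the secondary C7 hydroxyl, or acyl migration from O10 to O7 under DMAP. The fallback sets out from 18 and 21 and comes back at 22. Acid 21 is converted with oxalyl chloride and catalytic DMF into (E)-4-(tert-butyldimethylsilyloxy)cinnamoyl chloride F9, and 18 is acylated with F9 under Me2SnCl2 catalysis (K2CO3, THF, rt). The tin centre chelates the O7/O10 diol and delivers the acyl group to the primary oxygen, which is organotin-directed regioselective acylation of diols in place of undirected carbodiimide coupling.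

Further compounds
F1 | step 6 | C9-epimer of aldol 12 (formyl trans to the malonate branch) | O=C[C@@H]1[C@@H](C(C(=O)OC)C(=O)OC)C[C@@H]2OC(C)(C)OC[C@]12O
F2 | step 6 | C9-epimer of tetraol 13 | OC[C@@H]1[C@@H](C(CO)CO)C[C@@H]2OC(C)(C)OC[C@]12O
F3 | step 6 | C9-epimer of trialdehyde 14 | O=C[C@@H]1[C@@H](C(C=O)C=O)C[C@@H]2OC(C)(C)OC[C@]12O
F4 | step 8 | 8-O-trimethylsilyl ether of aldol 12 | O=C[C@H]1[C@@H](C(C(=O)OC)C(=O)OC)C[C@@H]2OC(C)(C)OC[C@]12O[Si](C)(C)C
F5 | step 8 | 8-O-trimethylsilyl ether of tetraol 13 | OC[C@H]1[C@@H](C(CO)CO)C[C@@H]2OC(C)(C)OC[C@]12O[Si](C)(C)C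
F6 | step 8 | 8-O-trimethylsilyl ether of trialdehyde 14 | O=C[C@H]1[C@@H](C(C=O)C=O)C[C@@H]2OC(C)(C)OC[C@]12O[Si](C)(C)C
F7 | step 8 | 8-O-trimethylsilyl ether of lactol 15 | OC1OC=C(C=O)[C@H]2C[C@@H]3OC(C)(C)OC[C@]3(O[Si](C)(C)C)[C@@H]12
F8 | step 8 | 8-O-trimethylsilyl ether of ester 17 | CC[C@H](C)CC(=O)O[C@@H]1OC=C(C=O)[C@H]2C[C@@H]3OC(C)(C)OC[C@]3(O[Si](C)(C)C)[C@@H]12
F9 | step 12 | (E)-4-(tert-butyldimethylsilyloxy)cinnamoyl chloride | O=C(Cl)/C=C/c1ccc(O[Si](C)(C)C(C)(C)C)cc1
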